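(The earlier runs and the new flask stem from a simulated flask on assumed constants; scatter was added.)

- A small charge of target, 4.00 mM in west, 6.00 mM in south-west and 10.0 mM in north-east, is what differs between these flasks, and I ask whether the target's share at 40 h still shows it.

the same everywhere: solid substrate 0.20 M
- ash: target 3.2 mM; run made earlier
- maple: target 8.1 mM; run made earlier
- west: target 4.00 mM; time 40 h
- south-west: target 6.00 mM; time 40 h
- north-east: target 10.0 mM; time 40 h

- ash (time / h: target / %, isomer of the product / %): 2.50: 19.5, 1.1; 5.00: 37.8, 8.4; 12.0: 59.8, 42.0; 30.0: 12.6, 89.1
- maple (time / h: target / %, isomer of the product / %): 8.00: 53.6, 21.9; 15.0: 45.6, 58.8; 20.0: 29.1, 74.9; 30.0: 13.4, 91.6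

(scatter of a reading: 0.3 percentage points)

1. share of target in all that became target or isomer of the product for west, south-west, north-east, in this order
2. the shape of the row from first to last (falls all the way / falls, then rises / hardly changes / rises, then falls / rises all the way)

- solid substrate is a solid; its amount is given per volume of the solution
- at the start none of the solid substrate is in solution
- "hardly changes" means that all values lie within two and a half points (for a concentration: within two and a half percent of the largest)

- In maple, target plus isomer of the product reads 104% at 20.0 h, close to the 104% that the solid substrate and the starting target can give, so I read the later maple readings as decay of target.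
- Maple's target falls from 29.1% to 13.4% in 10.0 h, from which I read 8.94 h; this is the tail half-life, the first-order half-life of target once the feed has ended.
- From 30.0 h to 40 h it multiplies a share by 0.460, so I carry the shares of 12.4% in ash and 12.8% in maple on to estimates of 5.71% and 5.88%.
- Turned round, the row leaves "hardly changes" if its values spread over more than 2.5 percentage points at 40 h.
- Taking the gap as proportional to the charge, and the row's span as 1.22 times the span of ash and maple, ash and maple would have to stand 4.4 points apart at 30.0 h.
- They stand 0.37 points apart, and the required gap is ten times that; each reading scatters by 0.3 points, so the sign of this gap means little, and I commit to a flat row between 5.71% and 5.88%.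
- The forecast gives 5.7%, 5.7% and 5.6%, in its words “so the row hardly changes”.
- The flasks give 5.88%, 5.85% and 5.81%: hardly changes.

    starting material + target → 2 target (k = 120 L mol⁻¹ h⁻¹)
    starting material → target (k = 0.00450 h⁻¹)
    solid substrate ⇌ starting material, rate k3*(cs3 - [starting material]) while solid is left; crystals form when [starting material] > cs3 (solubility = 0.190 M, k = 0.0980 h⁻¹)
    target ⇌ isomer of the product (K = 60.0, k = 0.0910 h⁻¹)
    2 starting material → self-condensation product (k = 9.60 × 10⁻⁴ L mol⁻¹ h⁻¹)

- In west, target and isomer of the product relax by this step alone, both ways together, with a half-life of 7.49 h, shorter than the 40 h of the run. In west, 8.94 h takes the 29.2% of target at 20.0 h to 6.19% at 40.0 h, and the flask holds 6.00%. In north-east, it takes 29.6% to 6.28%, and at 40.0 h the flask holds 6.10%.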